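# Proposed total synthesis of (13Z)-19-acetoxylabda-8(17),13-dien-15-oic acid (CNP0360430.3)

## The problem

The target is a trans-fused decalin (rings A and B) with an exocyclic methylene at C8, quaternary carbons C4 and C10 on either side of C5, and a five-carbon chain on C9 that ends in a Z-trisubstituted enoic acid. Four stereocentres must be set: C4 (C18 α, C19 β), C5 (H α), C10 (C20 β) and C9 (H α, chain β and equatorial). C19 and C20 are syn-diaxial on ring A.

C9 lies next to C8 and can be left to equilibration while C8 is a ketone. C10 can be set from C5 by an alkylation anti to the C6 substituent. The C4/C5 relation has no such handle, because a methyl and an oxymethyl group are of similar size. It must therefore come from a ring or a concerted step, and that step must also bring in the absolute configuration.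

Several groups are fragile. The exocyclic alkene moves into the ring under acid and adds boranes and hydrogen. The Z-enoic acid drifts to E when it is activated or deprotonated at its γ positions. The primary acetate would not survive the hydroxide or hydride that a late ester at C15 or C19 would need. C5 is epimerizable whenever C6 is a carbonyl group.

The chain C19–C4(C18)–C5–C6, with C19 at the acid level, is the skeleton of a 3-methylbutenolide: C19 is the lactone carbonyl, C4 the α carbon, C5 the β carbon and C6 the acetal carbon. The other ring A atoms, C3–C2–C1–C10(C20), form a pentadiene, so ring A is a cyclohexene that a [4+2] addition across C4=C5 can close. C6 can carry a chiral alkoxy group to direct the face, and an oxygen on C1 (absent from the target) steers the regiochemistry and later allows C10 to be made quaternary.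

## Retrosynthesis

**C12–C13 (30 ⇒ 29 ⇒ 24 + 27).** The acid 30 is uncovered last from its 2-(trimethylsilyl)ethyl ester 29, which fluoride cleaves without touching the acetate. Ester 29 is cut at the sp3–sp2 bond C12–C13 into the primary iodide 24 and the Z-iodoenoate 27. A cut at C13=C14 would mean olefination of a C13 methyl ketone, where methyl and chain are too alike for Z control. The chosen cut moves the geometric problem to a four-carbon reagent: 27 comes from but-2-ynoic acid 25 through the Z acid 26. The forward coupling must proceed with retention and tolerate the acetate and the exocyclic alkene.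

**Functional groups at C19, C12 and C8 (24 ⇒ 23 ⇒ 22 ⇒ 21 ⇒ 20).** No skeletal bond is cut except C8=C17. Iodo acetate 24 comes from iodo alcohol 23 and this from diol 22, whose two hydroxyls differ sharply: C19–OH is neopentyl and axial, C12–OH is unhindered. Both arise in one hydride reduction of diester 21, so the two oxidation levels delivered by earlier steps are used without protecting groups. The methylene of 21 comes from ketone 20 by olefination, placed before the hydride step.

**C9–C11 (20 ⇒ 18 ⇒ 16).** The two-carbon ester arm on C9 is removed to give enone 16. The enone is preferred to a saturated 8-ketone, which would be alkylated at C7: in 16 the C7 position is vinylic and C9 is the only α' site. The precursor has no C9 stereocentre and no side chain. The forward reaction need not control C9, because hydrogenation to 19 followed by base equilibration delivers the equatorial chain of 20.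

**C6–C7 (16 ⇒ 14 ⇒ 13).** Ring B is opened at the enone double bond to the keto aldehyde 14, which is the methanolysis product of the lactone acetal 13. The lactone acetal is a mask that delivers C6 as an aldehyde and C19 as an ester in one operation and returns the auxiliary. A cut at C5–C6 or C8–C9 would give up the C5 centre or require a secondary electrophile at C9. The forward aldol has only one productive ring size and must outrun epimerization at C5.

**Adjusting C1 and C8 (13 ⇒ 12 ⇒ 11 ⇒ 9).** The acetonyl group of 13 is an oxidized allyl group (12). The C1=C2 alkene of 12 is the reduction product of enol triflate 11, which comes from enone 9 by conjugate reduction and trapping. The unwanted C1 oxygen is thus removed under mild conditions, and the alkene left behind is hydrogenated later together with the ring B alkene.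

**C9–C10 (9 ⇒ 7).** The allyl group is removed from C10 to give enone 7. In 7 the only acidic hydrogen is on C10 (C2 is vinylic, C4 is quaternary), so the regiochemistry of enolate formation is not in question. The forward alkylation must enter anti to C6, on the convex face of the cis-fused bicycle.

**Oxidation level (7 ⇒ 6).** Enone 7 is the dehydrogenation product of silyl enol ether 6. The extra unsaturation is introduced deliberately so that the enolate chemistry at C10 is regiospecific; it costs no step compared with hydrolysing 6 and re-forming an enolate.

**C3–C4 and C5–C10 (6 ⇒ 3 + 5).** Ring A is opened by a retro-[4+2] into the enantiopure butenolide acetal 3 and silyloxydiene 5. This removes one ring, two bonds and three stereocentres at once, and leaves two compounds of five skeletal carbons each. The forward reaction must be face-selective (anti to the alkoxy group) and regioselective (C10 to C5).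

**Starting materials (3 ⇒ 1 + 2; 5 ⇒ 4).** Butenolide 3 is the menthyl acetal of lactol 1 with menthol 2. Diene 5 is the silyl enol ether of ethyl vinyl ketone 4.

## Roads not taken

**Alternative 1:** The cut is at C12–C13 and C14–C15. A C12 bromide A1 carrying a silyl ether at C19 would be converted through its Grignard reagent and CuBr·SMe2 into an alkylcopper. This adds syn across the triple bond of the C3 alkyne, and the alkenylcopper is carboxylated to the Z acid A2.
- Merits: the Z geometry follows from the mechanism, and three carbons and the free acid arrive in one operation. The chosen plan needs four operations for the same result (steps 16 to 19), so as an endgame this road is shorter and in that respect better.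
- Weak points: it answers only the last five carbons and presupposes the whole decalin with C4, C5, C9 and C10 in place. It spends a stoichiometric organocopper derived from the most valuable intermediate. The Grignard stage excludes the acetate, so C19 must be carried as a silyl ether and exchanged afterwards in the presence of the free enoic acid.
- Comparison: the chosen plan installs the acetate before the coupling and never exchanges it, fixes the geometry in a small reagent before it meets the decalin, and uses a catalytic coupling. Above all it includes a solution for the ring system.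

**Alternative 2:** The cut is at C4–C5 and C9–C10. An acyclic β-keto ester A3 bearing an 8-phenylmenthyl ester and two E-trisubstituted alkenes would be oxidized by Mn(OAc)3 with Cu(OAc)2. The resulting radical closes ring A and then ring B, and oxidation of the tertiary C8 radical leaves the exocyclic alkene of A4.
- Merits: both rings, all four ring stereocentres, the methylene and carbons C11 to C13 are formed in one step from a linear precursor. It reaches the bicyclic core in far fewer steps than the chosen plan, which needs nine steps from 6 to reach 21.
- Weak points: the absolute configuration rests on an ester auxiliary acting on a radical cyclization, where induction is moderate and hard to predict. The termination can give endocyclic alkene isomers besides the 8(17) isomer. The C3 ketone must then be removed next to quaternary C4 in the presence of the exocyclic alkene. The Z acid would still have to be made from a C13 ketone.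
- Comparison: the chosen plan is longer. It sets against this a concerted step with dependable facial control from a crystalline auxiliary acetal, a C19/C6 relation fixed by a ring and not by a transition-state preference, no alkene regiochemistry to control, and a Z alkene taken from a stereodefined vinyl iodide.

**Alternative 3:** The cut is at C8–C9. A monocyclic vinyl bromide A5, with an enoate on C10 and a 3-bromobut-3-enyl chain on C5, would be treated with Bu3SnH and AIBN. The C8 vinyl radical adds 6-exo to C9 and gives A6 with ring B closed.
- Merits: ring B, the exocyclic methylene and C9 are made in one neutral step that tolerates the acetate. This replaces the aldol, alkylation, hydrogenation and Wittig steps of the chosen plan (steps 9 to 12) and is the more elegant ring B closure.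
- Weak points: A5 must already contain C4, C5 and C10 with both quaternary centres, which is the hard part and is left open. C9 is set kinetically by addition to a carbon attached to quaternary C10, where hydrogen transfer and direct reduction of the vinyl radical compete. A6 ends in a C12 ester next to the C19 acetate, so chain extension needs a protecting-group change.
- Comparison: the chosen plan supplies the ring A triad with absolute control and sets C9 under thermodynamic control, which is safer though longer.

Key step: step 3

Assumptions:
- Lactol 1 is taken as purchasable; if it must be made, dye-sensitized photooxygenation of 3-methyl-2-furoic acid gives it in one step.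
- As in the unmethylated series, the (5R) epimer of 3 is taken to be the one that crystallizes; if the (5S) epimer crystallized, (1S,2R,5S)-menthol would give the (5R) acetal as the crystalline form, and only the acetal carbon matters for step 3.

## Route

Compounds 6 to 13 are described with labdane numbering: ring A is C1–C5 and C10, the lactone runs from C19 (on C4) to the acetal carbon C6 (on C5).

Step 1
Reactants: 1 5-hydroxy-3-methylfuran-2(5H)-one; 2 (1R,2S,5R)-menthol
Product: 3 (5R)-5-[(1R,2S,5R)-menthyloxy]-3-methylfuran-2(5H)-one
Conditions: TsOH·H2O (cat.), toluene, reflux, Dean–Stark; crystallization from hexane, mother liquor re-equilibrated with TsOH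
Reagents that add atoms: none
Why: Acid-catalysed acetalization of the lactol; the two acetal epimers interconvert through the oxocarbenium ion, so crystallization should drain the mixture into the (5R) diastereomer (crystallization-induced diastereomer transformation), as known for the parent 5-menthyloxyfuranone.

Step 2
Reactants: 4 ethyl vinyl ketone
Product: 5 (Z)-3-(tert-butyldimethylsilyloxy)penta-1,3-diene
Conditions: TBSOTf, Et3N, Et2O, 0 °C
Reagents that add atoms: tert-butyldimethylsilyl trifluoromethanesulfonate, CC(C)(C)[Si](C)(C)OS(=O)(=O)C(F)(F)F
Why: Soft enolization and O-silylation of the enone gives the 2-silyloxydiene; ethyl ketones give the Z enol ether under these conditions, which places the methyl group on the outside of the s-cis diene.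

Step 3
Reactants: 3 (5R)-5-[(1R,2S,5R)-menthyloxy]-3-methylfuran-2(5H)-one; 5 (Z)-3-(tert-butyldimethylsilyloxy)penta-1,3-diene
Product: 6 Diels–Alder adduct (cis-fused ring A lactone acetal with C1 silyl enol ether)
Conditions: 5 (2.5 equiv), BHT (cat.), toluene, 140 °C, sealed tube (base-washed glass)
Reagents that add atoms: none
Why: Thermal normal-demand Diels–Alder reaction, concerted but asynchronous: the enol-ether β carbon of 5 (C10, the methyl-bearing terminus) bonds first to the electrophilic β carbon of the butenolide (C5), and the CH2 terminus (C3) then closes onto the methyl-bearing α carbon (C4). The closest known reaction type is the cycloaddition of enantiopure 5-alkoxyfuran-2(5H)-ones with 2-silyloxydienes, which takes place on the face anti to the alkoxy group. Ring A closes as a six-membered ring in the [4+2] mode, suprafacial on both partners, so the lactone must end cis-fused with C19 and C6 cis. C4 and C5 are set together by the face of attack, which the (5R) acetal carbon C6 controls because its menthyloxy group shields its own side; C10 follows the endo preference (methyl syn to the lactone) and is provisional, since step 5 passes through its enolate. The step needs facial and regiochemical selectivity: the first comes from the acetal, the second from the silyloxy group on C1 (carbonyl-bearing C4 para to it), helped by the fact that the other orientation would join the two more substituted termini. The α-methyl group slows the dienophile, hence the excess of diene, the temperature and the radical inhibitor.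

Step 4
Reactants: 6 Diels–Alder adduct
Product: 7 1-oxo-Δ2 enone lactone acetal
Conditions: Pd(OAc)2 (1.1 equiv), MeCN, 40 °C
Reagents that add atoms: none
Why: Saegusa–Ito oxidation: the silyl enol ether gives a palladium enolate at C2 and β-hydride elimination from C3 gives the C2=C3 enone, its position fixed by the enol ether from step 3. In 7 the only acidic hydrogen is on C10, because C4 is quaternary and offers no γ hydrogen.

Step 5
Reactants: 7 1-oxo-Δ2 enone lactone acetal
Product: 9 10α-allyl-10β-methyl-1-oxo-Δ2 lactone acetal, via lithium dienolate 8 (not isolated)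
Conditions: LiN(i-Pr)2, THF, −78 °C; allyl bromide, DMPU, −78 → 0 °C
Reagents that add atoms: allyl bromide, C=CCBr
Why: Kinetic α'-deprotonation of the cyclohexenone gives the cross-conjugated dienolate, which is C-alkylated at C10 by the allylic halide (enolate alkylation). The electrophile should enter on the convex α face of the cis-fused bicycle, anti to C6 on the neighbouring C5, so that C20 ends β and the new C9 is trans to C6 as the trans-decalin requires.

Step 6
Reactants: 9 10α-allyl-10β-methyl-1-oxo-Δ2 lactone acetal
Product: 11 C1 enol triflate (C1=C2), via lithium enolate 10 (not isolated)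
Conditions: LiBH(s-Bu)3, THF, −78 °C; then PhNTf2, −78 → 0 °C
Reagents that add atoms: N-phenylbis(trifluoromethanesulfonimide), O=S(=O)(N(c1ccccc1)S(=O)(=O)C(F)(F)F)C(F)(F)F
Why: Conjugate reduction with enolate trapping: the bulky borohydride delivers hydride to the unsubstituted β carbon C3 of an enone whose carbonyl is shielded by quaternary C10, and the regiodefined C1–C2 enolate is triflated on oxygen.

Step 7
Reactants: 11 C1 enol triflate
Product: 12 10α-allyl Δ1 lactone acetal
Conditions: Pd(OAc)2 (5 mol %), PPh3, HCO2H, n-Bu3N, DMF, 60 °C
Reagents that add atoms: none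
Why: Palladium-catalysed formate reduction of an enol triflate (oxidative addition, formate exchange, decarboxylation, reductive elimination) removes the C1 oxygen under conditions that leave the lactone acetal and the allyl group alone. The resulting C1=C2 alkene is saturated later in step 11.

Step 8
Reactants: 12 10α-allyl Δ1 lactone acetal
Product: 13 10α-(2-oxopropyl) Δ1 lactone acetal
Conditions: PdCl2 (10 mol %), CuCl (1 equiv), O2 (1 atm), DMF/H2O (7:1), rt
Reagents that add atoms: water, O
Why: Tsuji–Wacker oxidation: Markovnikov hydroxypalladation of the terminal alkene gives the methyl ketone C9H2–C8(=O)–C7H3. The internal ring alkene reacts much more slowly and the acetal should survive the nearly neutral medium.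

Step 9
Reactants: 13 10α-(2-oxopropyl) Δ1 lactone acetal
Product: 16 methyl 8-oxo-11,12,13,14,15,16,17-heptanorlabda-1,6-dien-19-oate, via aldehyde ester 14 (not isolated), via aldol 15 (not isolated)
Conditions: NaOMe (0.5 equiv), MeOH, 0 °C → rt
Reagents that add atoms: methanol, CO
Why: Methoxide opens the acylal-type lactone at C19, and the hemiacetal alkoxide collapses to the C6 aldehyde and menthol. Intramolecular aldol condensation of the methyl ketone (C7) onto C6 can form only the six-membered ring B, and dehydration gives the enone. C5 keeps the configuration from step 3, and C6 and C9 are trans on ring A, so the decalin closes trans.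

Step 10
Reactants: 16 methyl 8-oxo-11,12,13,14,15,16,17-heptanorlabda-1,6-dien-19-oate
Product: 18 dimethyl 8-oxo-13,14,15,16,17-pentanorlabda-1,6-diene-12,19-dioate (C9 epimers), via lithium dienolate 17 (not isolated)
Conditions: LiN(i-Pr)2, THF, −78 °C; BrCH2CO2Me, DMPU, −78 → −20 °C
Reagents that add atoms: methyl bromoacetate, COC(=O)CBr
Why: Kinetic deprotonation of the enone at its only α' position C9 (C7 is vinylic) and alkylation by the reactive α-bromo ester. C9 is not controlled here: attack anti to the axial C20 methyl is expected to favour the axial chain, which step 11 corrects.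

Step 11
Reactants: 18 dimethyl 8-oxo-13,14,15,16,17-pentanorlabda-1,6-diene-12,19-dioate (C9 epimers)
Product: 20 dimethyl 8-oxo-13,14,15,16,17-pentanorlabdane-12,19-dioate (9α-H), via saturated keto diester 19 (not isolated)
Conditions: H2 (1 atm), Pd/C, EtOAc, rt; filter; NaOMe (cat.), MeOH, rt
Reagents that add atoms: none
Why: Heterogeneous hydrogenation saturates both disubstituted ring alkenes and leaves the ketone and esters. Methoxide then equilibrates C9 through the C8 enolate to the equatorial β chain, the stable arrangement of 8-oxolabdanes, which fixes 9α-H.

Step 12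
Reactants: 20 dimethyl 8-oxo-13,14,15,16,17-pentanorlabdane-12,19-dioate (9α-H)
Product: 21 dimethyl 13,14,15,16-tetranorlabd-8(17)-ene-12,19-dioate
Conditions: Ph3PCH3Br, KOt-Bu, THF, 0 → 50 °C
Reagents that add atoms: methyltriphenylphosphonium bromide, C[P+](c1ccccc1)(c1ccccc1)c1ccccc1.[Br-]
Why: Wittig methylenation of the C8 ketone; the ester carbonyls do not react with the non-stabilized ylide. C9 is already at its thermodynamic configuration, so reversible enolization by the basic ylide cannot degrade it.

Step 13
Reactants: 21 dimethyl 13,14,15,16-tetranorlabd-8(17)-ene-12,19-dioate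
Product: 22 13,14,15,16-tetranorlabd-8(17)-ene-12,19-diol
Conditions: LiAlH4, THF, 0 °C → reflux
Reagents that add atoms: none
Why: Hydride reduction of both esters to primary alcohols; the hindered axial C19 ester needs the reflux, and the isolated alkene is inert.

Step 14
Reactants: 22 13,14,15,16-tetranorlabd-8(17)-ene-12,19-diol
Product: 23 12-iodo-13,14,15,16-tetranorlabd-8(17)-en-19-ol
Conditions: PPh3, I2, imidazole, CH2Cl2, 0 °C (reagent premixed)
Reagents that add atoms: iodine, II
Why: Appel-type iodination by backside displacement of the alkoxyphosphonium ion. The unhindered C12 alcohol reacts, whereas the neopentyl C19 position cannot be displaced and is returned as the alcohol on work-up.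

Step 15
Reactants: 23 12-iodo-13,14,15,16-tetranorlabd-8(17)-en-19-ol
Product: 24 12-iodo-13,14,15,16-tetranorlabd-8(17)-en-19-yl acetate
Conditions: Ac2O, pyridine, DMAP (cat.), CH2Cl2, rt
Reagents that add atoms: acetic anhydride, CC(=O)OC(C)=O
Why: DMAP-catalysed acylation of the hindered primary alcohol; the acetate of the target is installed here and never removed.

Step 16
Reactants: 25 but-2-ynoic acid
Product: 26 (Z)-3-iodobut-2-enoic acid
Conditions: NaI, AcOH, 110 °C
Reagents that add atoms: sodium iodide, [Na+].[I-]
Why: Hydroiodination of a 2-ynoic acid: conjugate addition of iodide and protonation of the allenolate give net anti addition, so iodine and carboxyl end cis (Z).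

Step 17
Reactants: 26 (Z)-3-iodobut-2-enoic acid
Product: 27 2-(trimethylsilyl)ethyl (Z)-3-iodobut-2-enoate
Conditions: Me3SiCH2CH2OH, DCC, DMAP (cat.), CH2Cl2, 0 °C
Reagents that add atoms: 2-(trimethylsilyl)ethanol, C[Si](C)(C)CCO
Why: Steglich esterification at low temperature; the β-methyl group slows addition–elimination at C3, so the alkene geometry should be kept.

Step 18
Reactants: 24 12-iodo-13,14,15,16-tetranorlabd-8(17)-en-19-yl acetate; 27 2-(trimethylsilyl)ethyl (Z)-3-iodobut-2-enoate
Product: 29 2-(trimethylsilyl)ethyl (13Z)-19-acetoxylabda-8(17),13-dien-15-oate, via alkylzinc iodide 28 (not isolated)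
Conditions: Zn (activated with BrCH2CH2Br and Me3SiCl), LiCl, THF, 40 °C; then 27, Pd(PPh3)4 (5 mol %), THF, rt
Reagents that add atoms: none
Why: Direct zinc insertion into the primary iodide gives an alkylzinc iodide that tolerates the acetate and the alkene. Negishi coupling with the vinyl iodide proceeds with retention at the sp2 carbon, so C12 ends cis to the ester carbon, which is the 13Z geometry.

Step 19
Reactants: 29 2-(trimethylsilyl)ethyl (13Z)-19-acetoxylabda-8(17),13-dien-15-oate
Product: 30 (13Z)-19-acetoxylabda-8(17),13-dien-15-oic acid
Conditions: Bu4NF, THF, 0 °C → rt; then cold 0.5 M HCl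
Reagents that add atoms: none
Why: Fluoride attacks silicon and the 2-silylethyl ester fragments to the carboxylate, ethene and Me3SiF (β-elimination); the neopentyl acetate, the exocyclic alkene and the Z-enoate are not affected, and brief cold acid only protonates the carboxylate.

## Compound list

Decalins 15 to 30 have 18-CH3 α, C19 β (axial), 5α-H and 10β-CH3; from 20 onward also 9α-H (chain β).

1 | 5-hydroxy-3-methylfuran-2(5H)-one (racemic lactol) | CC1=CC(O)OC1=O | starting material
2 | (1R,2S,5R)-menthol | CC(C)[C@@H]1CC[C@@H](C)C[C@H]1O | starting material
3 | (5R)-5-[(1R,2S,5R)-menthyloxy]-3-methylfuran-2(5H)-one | CC1=C[C@H](O[C@@H]2C[C@H](C)CC[C@H]2C(C)C)OC1=O | intermediate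
4 | ethyl vinyl ketone (pent-1-en-3-one) | CCC(=O)C=C | starting material
5 | (Z)-3-(tert-butyldimethylsilyloxy)penta-1,3-diene | C=C/C(O[Si](C)(C)C(C)(C)C)=C/C | intermediate
6 | Diels–Alder adduct: cis-fused ring A γ-lactone acetal with C1(OTBS)=C2; 18-CH3 α, lactone carbonyl C19 β, 5α-H, (6R)-menthyloxy on acetal C6 anti to C10, 10α-H and 20-CH3 β | C[C@]12CC=C(O[Si](C)(C)C(C)(C)C)[C@@H](C)[C@H]1[C@H](O[C@@H]3C[C@H](C)CC[C@H]3C(C)C)OC2=O | intermediate
7 | 1-oxo-Δ2 enone of the same lactone acetal (C10–H; either C10 epimer serves) | C[C@]12C=CC(=O)[C@@H](C)[C@H]1[C@H](O[C@@H]3C[C@H](C)CC[C@H]3C(C)C)OC2=O | intermediate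
8 | lithium dienolate of 7 (C1(OLi)=C10, C2=C3) | C[C@]12C=CC(O[Li])=C(C)[C@H]1[C@H](O[C@@H]3C[C@H](C)CC[C@H]3C(C)C)OC2=O | intermediate
9 | 10α-allyl-10β-methyl-1-oxo-Δ2 lactone acetal (allyl = C9–C8=C7) | C[C@]12C=CC(=O)[C@](C)(CC=C)[C@H]1[C@H](O[C@@H]3C[C@H](C)CC[C@H]3C(C)C)OC2=O | intermediate
10 | lithium enolate C1(OLi)=C2 of the 2,3-dihydro ketone from 9 | C[C@]12CC=C(O[Li])[C@](C)(CC=C)[C@H]1[C@H](O[C@@H]3C[C@H](C)CC[C@H]3C(C)C)OC2=O | intermediate
11 | C1 enol triflate (C1(OTf)=C2) of the 10α-allyl lactone acetal | C[C@]12CC=C(OS(=O)(=O)C(F)(F)F)[C@](C)(CC=C)[C@H]1[C@H](O[C@@H]3C[C@H](C)CC[C@H]3C(C)C)OC2=O | intermediate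
12 | 10α-allyl-10β-methyl Δ1 lactone acetal | C[C@]12CC=C[C@](C)(CC=C)[C@H]1[C@H](O[C@@H]3C[C@H](C)CC[C@H]3C(C)C)OC2=O | intermediate
13 | 10α-(2-oxopropyl)-10β-methyl Δ1 lactone acetal | C[C@]12CC=C[C@](C)(CC(C)=O)[C@H]1[C@H](O[C@@H]3C[C@H](C)CC[C@H]3C(C)C)OC2=O | intermediate
14 | monocyclic aldehyde ester: cyclohex-1-ene with C4 (CH3 α, CO2Me β), C5 (CHO β, H α), C10 (CH3 β, CH2COCH3 α) | C[C@]1(C(=O)OC)CC=C[C@](C)(CC(C)=O)[C@H]1C=O | intermediate
15 | methyl 6-hydroxy-8-oxo-11,12,13,14,15,16,17-heptanorlabd-1-en-19-oate (C6 epimers) | O=C1CC(O)[C@H]2[C@@](C)(C(=O)OC)CC=C[C@]2(C)C1 | intermediate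
16 | methyl 8-oxo-11,12,13,14,15,16,17-heptanorlabda-1,6-dien-19-oate | O=C1C=C[C@H]2[C@@](C)(C(=O)OC)CC=C[C@]2(C)C1 | intermediate
17 | lithium dienolate of 16 (C8(OLi)=C9, C6=C7) | [Li]OC=1C=C[C@H]2[C@@](C)(C(=O)OC)CC=C[C@]2(C)C=1 | intermediate
18 | dimethyl 8-oxo-13,14,15,16,17-pentanorlabda-1,6-diene-12,19-dioate (C9 epimers) | O=C1C=C[C@H]2[C@@](C)(C(=O)OC)CC=C[C@]2(C)C1CC(=O)OC | intermediate
19 | dimethyl 8-oxo-13,14,15,16,17-pentanorlabdane-12,19-dioate (C9 epimers) | O=C1CC[C@H]2[C@@](C)(C(=O)OC)CCC[C@]2(C)C1CC(=O)OC | intermediate
20 | dimethyl 8-oxo-13,14,15,16,17-pentanorlabdane-12,19-dioate (9α-H) | O=C1CC[C@H]2[C@@](C)(C(=O)OC)CCC[C@]2(C)[C@H]1CC(=O)OC | intermediate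
21 | dimethyl 13,14,15,16-tetranorlabd-8(17)-ene-12,19-dioate | C=C1CC[C@H]2[C@@](C)(C(=O)OC)CCC[C@]2(C)[C@H]1CC(=O)OC | intermediate
22 | 13,14,15,16-tetranorlabd-8(17)-ene-12,19-diol | C=C1CC[C@H]2[C@@](C)(CO)CCC[C@]2(C)[C@H]1CCO | intermediate
23 | 12-iodo-13,14,15,16-tetranorlabd-8(17)-en-19-ol | C=C1CC[C@H]2[C@@](C)(CO)CCC[C@]2(C)[C@H]1CCI | intermediate
24 | 12-iodo-13,14,15,16-tetranorlabd-8(17)-en-19-yl acetate | C=C1CC[C@H]2[C@@](C)(COC(C)=O)CCC[C@]2(C)[C@H]1CCI | intermediate
25 | but-2-ynoic acid | CC#CC(=O)O | starting material
26 | (Z)-3-iodobut-2-enoic acid | C/C(I)=C/C(=O)O | intermediate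
27 | 2-(trimethylsilyl)ethyl (Z)-3-iodobut-2-enoate | C/C(I)=C/C(=O)OCC[Si](C)(C)C | intermediate
28 | (19-acetoxy-13,14,15,16-tetranorlabd-8(17)-en-12-yl)zinc iodide | C=C1CC[C@H]2[C@@](C)(COC(C)=O)CCC[C@]2(C)[C@H]1CC[Zn]I | intermediate
29 | 2-(trimethylsilyl)ethyl (13Z)-19-acetoxylabda-8(17),13-dien-15-oate | C=C1CC[C@H]2[C@@](C)(COC(C)=O)CCC[C@]2(C)[C@H]1CC/C(C)=C\C(=O)OCC[Si](C)(C)C | intermediate
30 | (13Z)-19-acetoxylabda-8(17),13-dien-15-oic acid (CNP0360430.3) | C=C1CC[C@H]2[C@@](C)(COC(C)=O)CCC[C@]2(C)[C@H]1CC/C(C)=C\C(=O)O | target

## Step count and least certain steps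

Total: 19 steps. Longest linear sequence: 16 steps (steps 1, 3 to 15, 18 and 19); steps 2, 16 and 17 are side branches.

**Step 3 (key step).** The most likely failure is low conversion: an α-methylated, trisubstituted dienophile meets a diene with only one donor group, and at the temperature needed the diene may polymerize or lose its silyl group. Some regiochemical leakage is possible, because the terminal methyl of the diene works against the silyloxy group. The fallback raises the diene HOMO; it sets out from 3 and returns at 7. Commercial (E)-4-methoxybut-3-en-2-one would be methylated at its methyl ketone carbon (LiN(i-Pr)2, MeI) to (E)-1-methoxypent-1-en-3-one F1 and silylated (TBSOTf, Et3N) to (1E,3Z)-1-methoxy-3-(tert-butyldimethylsilyloxy)penta-1,3-diene F2. Cycloaddition of F2 with 3 at 80 to 110 °C forms the same two bonds and gives the 3-methoxy adduct F3. Dilute HCl in THF then cleaves the enol ether and eliminates methanol to give enone 7, which makes step 4 unnecessary.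

**Step 5.** The risk is poor facial selectivity at C10, because the α methyl on C4 also lies on the convex face, together with some O-allylation of the dienolate. The fallback replaces substrate control by catalyst control; it sets out from 7 and returns at 9. Enone 7 would be converted (KN(SiMe3)2, allyl chloroformate) into the allyl dienol carbonate F4. Decarboxylative allylation with Pd2(dba)3 and a chiral phosphinooxazoline ligand, its enantiomer chosen to deliver the allyl group to the α face, then gives 9.

**Step 6.** The risk is carbonyl (1,2) reduction or attack on the lactone in place of conjugate hydride delivery, because C3 is flanked by quaternary C4. The fallback avoids conjugate reduction; it sets out from 9 and returns at 12, bypassing steps 6 and 7. Enone 9 would be condensed with tosylhydrazide (cat. TsOH, THF, 50 °C) to the tosylhydrazone F5. Reduction with catecholborane and warming with NaOAc (reductive 1,3-transposition by loss of sulfinate and dinitrogen from the allylic diazene) gives the C1=C2 alkene 12 directly.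

**Step 9.** The risk is epimerization at C5, through the enolizable aldehyde 14 or the dienolate of 16, which would lead to a cis-decalin; incomplete dehydration is a lesser concern. The fallback never liberates the aldehyde under base; it sets out from 13 and returns at 16. Kinetic enolization of the methyl ketone (LiN(i-Pr)2, Me3SiCl, −78 °C) gives the trimethylsilyl enol ether F6. TiCl4 in CH2Cl2 at −78 °C ionizes the acetal with loss of the menthyloxy group, and the intramolecular Mukaiyama-type addition closes ring B to the keto lactone F7 (8-oxo 19,6β-olide). K2CO3 and MeI in DMF, then DBU, open the β-acyloxy ketone by elimination and esterify the carboxylate to give 16.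

**Step 10.** The risk is slow alkylation at the C9 enolate carbon, which sits next to quaternary C10; proton transfer would then return enone or give double alkylation, and γ-deprotonation at C5 could compete. The fallback uses an aldehyde as a much more reactive electrophile; it sets out from 16 and returns at 20. The dienolate of 16 would be added to methyl glyoxylate to give the aldol F8, which is mesylated and eliminated (MsCl, Et3N; DBU) to the alkylidene keto ester F9. The hydrogenation of step 11 then saturates three C=C bonds instead of two, and the methoxide equilibration gives 20.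

## Further compounds

F1 | step 3 | (E)-1-methoxypent-1-en-3-one | CCC(=O)/C=C/OC
F2 | step 3 | (1E,3Z)-1-methoxy-3-(tert-butyldimethylsilyloxy)penta-1,3-diene | CO/C=C/C(O[Si](C)(C)C(C)(C)C)=C/C
F3 | step 3 | 3-methoxy analogue of adduct 6 (C3 and C10 epimers) | C[C@]12C(OC)C=C(O[Si](C)(C)C(C)(C)C)C(C)[C@H]1[C@H](O[C@@H]3C[C@H](C)CC[C@H]3C(C)C)OC2=O
F4 | step 5 | allyl dienol carbonate of 7 (C1(OCO2allyl)=C10) | C[C@]12C=CC(OC(=O)OCC=C)=C(C)[C@H]1[C@H](O[C@@H]3C[C@H](C)CC[C@H]3C(C)C)OC2=O
F5 | step 6 | tosylhydrazone of 9 | C[C@]12C=CC(=NNS(=O)(=O)c3ccc(C)cc3)[C@](C)(CC=C)[C@H]1[C@H](O[C@@H]4C[C@H](C)CC[C@H]4C(C)C)OC2=O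
F6 | step 9 | trimethylsilyl enol ether of 13 (C8(OSiMe3)=C7H2) | C[C@]12CC=C[C@](C)(CC(=C)O[Si](C)(C)C)[C@H]1[C@H](O[C@@H]3C[C@H](C)CC[C@H]3C(C)C)OC2=O
F7 | step 9 | 8-oxo-11,12,13,14,15,16,17-heptanorlabd-1-en-19,6β-olide | O=C1C[C@@H]3[C@H]2[C@@](C)(C(=O)O3)CC=C[C@]2(C)C1
F8 | step 10 | methyl 11-hydroxy-8-oxo-13,14,15,16,17-pentanorlabda-1,6-diene-12,19-dioate 19-methyl ester (aldol of 16 with methyl glyoxylate; C9 and C11 epimers) | O=C1C=C[C@H]2[C@@](C)(C(=O)OC)CC=C[C@]2(C)C1C(O)C(=O)OC
F9 | step 10 | dimethyl 8-oxo-13,14,15,16,17-pentanorlabda-1,6,9(11)-triene-12,19-dioate | O=C1C=C[C@H]2[C@@](C)(C(=O)OC)CC=C[C@]2(C)C1=CC(=O)OC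
A1 | alternative 1 | 12-bromo-19-(tert-butyldimethylsilyloxy)-13,14,15,16-tetranorlabd-8(17)-ene | C=C1CC[C@H]2[C@@](C)(CO[Si](C)(C)C(C)(C)C)CCC[C@]2(C)[C@H]1CCBr
A2 | alternative 1 | (13Z)-19-(tert-butyldimethylsilyloxy)labda-8(17),13-dien-15-oic acid | C=C1CC[C@H]2[C@@](C)(CO[Si](C)(C)C(C)(C)C)CCC[C@]2(C)[C@H]1CC/C(C)=C\C(=O)O
A3 | alternative 2 | 8-phenylmenthyl (6E,10E)-14,14-ethylenedioxy-2,6,10-trimethyl-3-oxopentadeca-6,10-dienoate | CC(C(=O)O[C@@H]1C[C@H](C)CC[C@H]1C(C)(C)c1ccccc1)C(=O)CC/C(C)=C/CC/C(C)=C/CCC1(C)OCCO1
A4 | alternative 2 | 8-phenylmenthyl 13,13-ethylenedioxy-3-oxo-14,15-dinorlabd-8(17)-en-19-oate | C=C1CC[C@H]2[C@@](C)(C(=O)O[C@@H]3C[C@H](C)CC[C@H]3C(C)(C)c3ccccc3)C(=O)CC[C@]2(C)[C@H]1CCC1(C)OCCO1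
A5 | alternative 3 | methyl (E)-3-[ring A with 4-(acetoxymethyl)-4,10-dimethyl and 5-(3-bromobut-3-enyl)]prop-2-enoate (8,9-seco precursor) | C=C(Br)CC[C@H]1[C@@](C)(COC(C)=O)CCC[C@]1(C)/C=C/C(=O)OC
A6 | alternative 3 | methyl 19-acetoxy-13,14,15,16-tetranorlabd-8(17)-en-12-oate | C=C1CC[C@H]2[C@@](C)(COC(C)=O)CCC[C@]2(C)[C@H]1CC(=O)OC
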